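**Plan**

- Retrosynthetic cuts, flavanone numbering: first the C2–C1' aryl bond, then the pyranone bonds O1–C2, C3–C4 and C4–C4a, then three A-ring bonds, C8a–C8, C6–C7 and C4a–C8a.
- Enabling feature: the A ring carries O1 on C8a, prenyl on C8, oxygen on C7, prenyl on C6, H on C5 and the acyl carbon on C4a. This contiguous O / C-prenyl / O / C-prenyl / H / C array maps onto a ketene carbon (C8a), the two carbons of a prenylated siloxyalkyne (C8, C7) and a prenyl-bearing vinylketene (C6, C5, C4a).
- Forward order: two acyclic fragments (vinyl diazoketone, siloxyalkyne) give the A ring by benzannulation. The pyranone ring follows by ortho-formylation, ethynylation and oxidative 6-endo cyclisation. The chromene unit, with its pyran ring already in place, is then joined at C2.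
- Stereochemistry: the single stereocentre, C2 (S), should come from ligand-controlled rhodium-catalysed 1,4-addition to the chromone; the final desilylation is buffered so that it is not scrambled.

Key step: step 6

Assumption: the facial sense of the rhodium 1,4-addition in step 11 is assigned by analogy with cyclic enones, where (S)-configured atropisomeric bisphosphines deliver the aryl group to the face that corresponds to 2S in a chromone; if the sense proves opposite, the antipodal ligand is used.

**Route**

Step 1
Reactants: 1 5-bromo-2-methylpent-2-ene; 2 acrolein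
Product: 4 7-methylocta-1,6-dien-3-ol (racemic), via homoprenylmagnesium bromide 3 (not isolated)
Conditions: Mg, THF, rt → 40 °C; then 2, THF, −78 → −20 °C; sat. aq NH4Cl
Reagents that add atoms: none
Why: Grignard 1,2-addition to an enal, in which the hard organomagnesium attacks the aldehyde carbon of acrolein at low temperature in preference to conjugate addition; the carbinol centre forms racemic and is removed in step 2.

Step 2
Reactants: 4 7-methylocta-1,6-dien-3-ol
Product: 5 7-methylocta-1,6-dien-3-one
Conditions: Dess–Martin periodinane (1.2 equiv), CH2Cl2, 0 °C → rt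
Reagents that add atoms: none
Why: Dess–Martin oxidation of a secondary allylic alcohol runs without amine base or heat, so the polymerisation-prone vinyl ketone should survive and the trisubstituted alkene is untouched.

Step 3
Reactants: 5 7-methylocta-1,6-dien-3-one
Product: 8 4-diazo-7-methylocta-1,6-dien-3-one, via lithium dienolate 6 (not isolated), via trifluoroacetyl diketone 7 (not isolated)
Conditions: LiHMDS (1.1 equiv), THF, −78 °C, slow addition of 5; CF3CO2CH2CF3 (1.2 equiv), −78 °C; 5% aq HCl work-up; crude 7, MsN3, Et3N, MeCN, rt
Reagents that add atoms: methanesulfonyl azide, CS(=O)(=O)N=[N+]=[N-]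
Why: Detrifluoroacetylative diazo transfer, in which C4 is the only enolisable position of 5, its kinetic lithium enolate is C-acylated by the trifluoroacetate, and the activated diketone hands its CF3CO group to the azide nitrogen as the α-diazoketone is released; the sequence is established for base-sensitive enones that fail in direct diazo transfer.

Step 4
Reactants: 9 4-methylpent-3-enoic acid
Product: 10 ethyl 4-methylpent-3-enoate
Conditions: EtI, K2CO3, DMF, rt
Reagents that add atoms: iodoethane, CCI
Why: SN2 O-alkylation of the carboxylate under mild base avoids the acid-catalysed γ-lactonisation and double-bond migration that Fischer esterification of this β,γ-unsaturated acid would risk.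

Step 5
Reactants: 10 ethyl 4-methylpent-3-enoate
Product: 13 triisopropyl[(5-methylhex-4-en-1-yn-1-yl)oxy]silane, via dibromo enolate 11 (not isolated), via lithium ynolate 12 (not isolated)
Conditions: CH2Br2, LiTMP, THF, −78 °C; 10; LiHMDS, −78 °C; n-BuLi, −78 °C → rt; TIPSCl, 0 °C → rt
Reagents that add atoms: dibromomethane, BrCBr; chlorotri(propan-2-yl)silane, CC(C)[Si](Cl)(C(C)C)C(C)C
Why: Kowalski ester homologation stopped at the ynolate: dibromomethyllithium adds to the ester carbonyl, the derived dibromo enolate undergoes bromine–lithium exchange and 1,2-shift of the alkyl group to the carbenoid carbon, and the bulky silyl chloride traps the ynolate on oxygen.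

Step 6
Reactants: 8 4-diazo-7-methylocta-1,6-dien-3-one; 13 triisopropyl[(5-methylhex-4-en-1-yn-1-yl)oxy]silane
Product: 18 2,4-bis(3-methylbut-2-en-1-yl)-3-(triisopropylsilyloxy)phenol, via vinylketene 14 (not isolated), via vinylcyclobutenone 15 (not isolated), via dienylketene 16 (not isolated), via cyclohexadienone 17 (not isolated)
Conditions: hν (254 nm, low-pressure Hg, Vycor), 13 (1.5 equiv), ClCH2CH2Cl, rt; then 80 °C
Reagents that add atoms: none
Why: Light expels N2 from 8 and the vinyl group migrates to the diazo carbon (Wolff rearrangement) to give vinylketene 14, whose C=C=O unit undergoes thermal [2+2] cycloaddition with 13 to vinylcyclobutenone 15; light or the later heating opens 15 by reversible four-electron conrotatory ring opening to dienylketene 16. The closest known reaction type is the Danheiser benzannulation in its photochemical Wolff variant with trialkylsiloxyalkynes, which delivers resorcinol monosilyl ethers. The A ring, the only ring formed, closes by thermal six-electron disrotatory electrocyclisation of 16 (ketene carbon C8a onto the vinyl terminus C4a, flavanone numbering) to cyclohexadienone 17, which tautomerises to the phenol. No stereocentre is created. The step needs regioselectivity in the [2+2] event, which the polarised ynol ether secures by bonding its nucleophilic prenyl-bearing carbon to the electrophilic ketene carbonyl carbon so that the siloxy carbon comes to lie between the two prenyl-bearing carbons, and chemoselectivity, which is secured because the trisubstituted prenyl alkenes are far poorer ketenophiles than the electron-rich alkyne used in excess. It also needs vinyl migration to outrun 1,2-hydrogen shift from the allylic CH2, which direct metal-free photolysis should favour, and because opening of 15 is reversible both dienylketene geometries should drain into the arene.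

Step 7
Reactants: 18 2,4-bis(3-methylbut-2-en-1-yl)-3-(triisopropylsilyloxy)phenol
Product: 19 2-hydroxy-3,5-bis(3-methylbut-2-en-1-yl)-4-(triisopropylsilyloxy)benzaldehyde
Conditions: MgCl2 (2 equiv), Et3N (4 equiv), (CH2O)n (6 equiv), MeCN, reflux; cold 1 M HCl work-up
Reagents that add atoms: paraformaldehyde (as formaldehyde), C=O
Why: Magnesium-mediated ortho-formylation (Casnati–Skattebøl), in which the chloromagnesium phenoxide delivers formaldehyde to the only free ortho position (the future C4a) and a second formaldehyde oxidises the benzylic alkoxide; no acid or electrophilic halogen touches the prenyl groups or the hindered silyl ether.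

Step 8
Reactants: 19 2-hydroxy-3,5-bis(3-methylbut-2-en-1-yl)-4-(triisopropylsilyloxy)benzaldehyde
Product: 20 1-[2-hydroxy-3,5-bis(3-methylbut-2-en-1-yl)-4-(triisopropylsilyloxy)phenyl]prop-2-yn-1-ol (racemic)
Conditions: HC≡CMgBr (3 equiv), THF, 0 °C → rt; sat. aq NH4Cl
Reagents that add atoms: ethynylmagnesium bromide, C#C[Mg]Br
Why: Grignard addition to an aldehyde, in which one equivalent is spent on the phenol and the magnesium phenoxide-chelated aldehyde is then attacked by the alkynyl nucleophile; the racemic carbinol centre is oxidised away in step 9.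

Step 9
Reactants: 20 1-[2-hydroxy-3,5-bis(3-methylbut-2-en-1-yl)-4-(triisopropylsilyloxy)phenyl]prop-2-yn-1-ol
Product: 22 6,8-bis(3-methylbut-2-en-1-yl)-7-(triisopropylsilyloxy)-4H-chromen-4-one, via ethynyl ketone 21 (not isolated)
Conditions: MnO2 (excess), CH2Cl2, rt; filter; K2CO3 (0.2 equiv), acetone, rt
Reagents that add atoms: none
Why: MnO2 selectively oxidises the doubly activated benzylic–propargylic alcohol, and the o-hydroxyaryl ethynyl ketone should cyclise by base-catalysed 6-endo-dig oxa-Michael addition of the phenoxide to the terminal alkyne carbon, the electronically matched mode for an unsubstituted ynone, giving the 2,3-unsubstituted chromone without acid.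

Step 10
Reactants: 23 6-bromo-2,2-dimethyl-2H-chromene
Product: 25 (2,2-dimethyl-2H-chromen-6-yl)boronic acid, via aryllithium 24 (not isolated)
Conditions: n-BuLi, THF, −78 °C; B(OiPr)3, −78 °C → rt; 1 M HCl
Reagents that add atoms: triisopropyl borate, CC(C)OB(OC(C)C)OC(C)C; water, O
Why: Bromine–lithium exchange at −78 °C is faster than any reaction at the chromene alkene, and borate trapping followed by hydrolysis is the standard route to an arylboronic acid.

Step 11
Reactants: 22 6,8-bis(3-methylbut-2-en-1-yl)-7-(triisopropylsilyloxy)-4H-chromen-4-one; 25 (2,2-dimethyl-2H-chromen-6-yl)boronic acid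
Product: 26 (2S)-2-(2,2-dimethyl-2H-chromen-6-yl)-6,8-bis(3-methylbut-2-en-1-yl)-7-(triisopropylsilyloxy)-2,3-dihydro-4H-chromen-4-one
Conditions: [RhOH((S)-MeO-F12-BIPHEP)]2 (3 mol% Rh), 25 (2 equiv), CH2Cl2/H2O, 20 °C
Reagents that add atoms: none
Why: Rhodium-catalysed asymmetric 1,4-addition of an arylboronic acid to a chromone (Hayashi–Miyaura type), in which the aryl–rhodium species inserts the C2=C3 bond on the enantioface left open by the (S)-biaryl bisphosphine, setting C2 as S, and water protonates the oxa-π-allyl rhodium; the electron-poor ligand in CH2Cl2/H2O without added base should disfavour 1,2-addition to the product and opening of the flavanone.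

Step 12
Reactants: 26 (2S)-2-(2,2-dimethyl-2H-chromen-6-yl)-6,8-bis(3-methylbut-2-en-1-yl)-7-(triisopropylsilyloxy)-2,3-dihydro-4H-chromen-4-one
Product: 27 (2S)-2-(2,2-dimethyl-2H-chromen-6-yl)-7-hydroxy-6,8-bis(3-methylbut-2-en-1-yl)-2,3-dihydro-4H-chromen-4-one (the target flavanone)
Conditions: TBAF, AcOH (1:1), THF, 0 °C
Reagents that add atoms: none
Why: Fluoride cleavage of the aryl silyl ether is eased by the para carbonyl that stabilises the departing phenoxide, and acetic acid buffering keeps the medium non-basic so the flavanone should not racemise through retro-oxa-Michael opening while the prenyl groups see no strong acid.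

**Compound list**

1 | 5-bromo-2-methylpent-2-ene | CC(C)=CCCBr | starting material
2 | acrolein (prop-2-enal) | C=CC=O | starting material
3 | (4-methylpent-3-en-1-yl)magnesium bromide | CC(C)=CCC[Mg]Br | intermediate
4 | 7-methylocta-1,6-dien-3-ol (racemic) | C=CC(O)CCC=C(C)C | intermediate
5 | 7-methylocta-1,6-dien-3-one | C=CC(=O)CCC=C(C)C | intermediate
6 | lithium 7-methylocta-1,3,6-trien-3-olate | C=CC([O-])=CCC=C(C)C.[Li+] | intermediate
7 | 1,1,1-trifluoro-3-(3-methylbut-2-en-1-yl)hex-5-ene-2,4-dione | C=CC(=O)C(CC=C(C)C)C(=O)C(F)(F)F | intermediate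
8 | 4-diazo-7-methylocta-1,6-dien-3-one | C=CC(=O)C(=[N+]=[N-])CC=C(C)C | intermediate
9 | 4-methylpent-3-enoic acid | CC(C)=CCC(=O)O | starting material
10 | ethyl 4-methylpent-3-enoate | CCOC(=O)CC=C(C)C | intermediate
11 | lithium 1,1-dibromo-5-methylhexa-1,4-dien-2-olate | CC(C)=CCC([O-])=C(Br)Br.[Li+] | intermediate
12 | lithium 5-methylhex-4-en-1-yn-1-olate | CC(C)=CCC#C[O-].[Li+] | intermediate
13 | triisopropyl[(5-methylhex-4-en-1-yn-1-yl)oxy]silane | CC(C)=CCC#CO[Si](C(C)C)(C(C)C)C(C)C | intermediate
14 | 2-(3-methylbut-2-en-1-yl)buta-1,3-dien-1-one | C=CC(CC=C(C)C)=C=O | intermediate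
15 | 4-ethenyl-2,4-bis(3-methylbut-2-en-1-yl)-3-(triisopropylsilyloxy)cyclobut-2-en-1-one (racemic) | C=CC1(CC=C(C)C)C(=O)C(CC=C(C)C)=C1O[Si](C(C)C)(C(C)C)C(C)C | intermediate
16 | (3E)-2,4-bis(3-methylbut-2-en-1-yl)-3-(triisopropylsilyloxy)hexa-1,3,5-trien-1-one | C=C/C(CC=C(C)C)=C(O[Si](C(C)C)(C(C)C)C(C)C)\C(CC=C(C)C)=C=O | intermediate
17 | 2,4-bis(3-methylbut-2-en-1-yl)-3-(triisopropylsilyloxy)cyclohexa-2,4-dien-1-one | O=C1CC=C(CC=C(C)C)C(O[Si](C(C)C)(C(C)C)C(C)C)=C1CC=C(C)C | intermediate
18 | 2,4-bis(3-methylbut-2-en-1-yl)-3-(triisopropylsilyloxy)phenol | CC(C)=CCc1ccc(O)c(CC=C(C)C)c1O[Si](C(C)C)(C(C)C)C(C)C | intermediate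
19 | 2-hydroxy-3,5-bis(3-methylbut-2-en-1-yl)-4-(triisopropylsilyloxy)benzaldehyde | CC(C)=CCc1cc(C=O)c(O)c(CC=C(C)C)c1O[Si](C(C)C)(C(C)C)C(C)C | intermediate
20 | 1-[2-hydroxy-3,5-bis(3-methylbut-2-en-1-yl)-4-(triisopropylsilyloxy)phenyl]prop-2-yn-1-ol (racemic) | C#CC(O)c1cc(CC=C(C)C)c(O[Si](C(C)C)(C(C)C)C(C)C)c(CC=C(C)C)c1O | intermediate
21 | 1-[2-hydroxy-3,5-bis(3-methylbut-2-en-1-yl)-4-(triisopropylsilyloxy)phenyl]prop-2-yn-1-one | C#CC(=O)c1cc(CC=C(C)C)c(O[Si](C(C)C)(C(C)C)C(C)C)c(CC=C(C)C)c1O | intermediate
22 | 6,8-bis(3-methylbut-2-en-1-yl)-7-(triisopropylsilyloxy)-4H-chromen-4-one | CC(C)=CCc1cc2c(c(CC=C(C)C)c1O[Si](C(C)C)(C(C)C)C(C)C)occc2=O | intermediate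
23 | 6-bromo-2,2-dimethyl-2H-chromene | CC1(C)C=Cc2cc(Br)ccc2O1 | starting material
24 | (2,2-dimethyl-2H-chromen-6-yl)lithium | CC1(C)C=Cc2cc([Li])ccc2O1 | intermediate
25 | (2,2-dimethyl-2H-chromen-6-yl)boronic acid | CC1(C)C=Cc2cc(B(O)O)ccc2O1 | intermediate
26 | (2S)-2-(2,2-dimethyl-2H-chromen-6-yl)-6,8-bis(3-methylbut-2-en-1-yl)-7-(triisopropylsilyloxy)-2,3-dihydro-4H-chromen-4-one | CC(C)=CCc1cc2c(c(CC=C(C)C)c1O[Si](C(C)C)(C(C)C)C(C)C)O[C@H](c1ccc3c(c1)C=CC(C)(C)O3)CC2=O | intermediate
27 | (2S)-2-(2,2-dimethyl-2H-chromen-6-yl)-7-hydroxy-6,8-bis(3-methylbut-2-en-1-yl)-2,3-dihydro-4H-chromen-4-one (the target flavanone) | CC(C)=CCc1cc2c(c(CC=C(C)C)c1O)O[C@H](c1ccc3c(c1)C=CC(C)(C)O3)CC2=O | target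

**Count and risks**

Total steps: 12. Longest linear sequence: 9 steps (steps 1, 2, 3, 6, 7, 8, 9, 11, 12).

Steps most likely to fail:

1. Step 6. After loss of nitrogen, 1,2-hydrogen shift from the allylic CH2 may compete with vinyl migration, and the ketene bearing an unsubstituted vinyl group may oligomerise or be photodegraded at 254 nm before the alkyne captures it. The fallback keeps the same ring construction but generates the vinylketene in the dark and without a carbene. It sets out from siloxyalkyne 13, for which a new partner is made. The dianion of crotonic acid (LDA, 2 equiv, THF, −78 °C) should be alkylated at the α-carbon by prenyl bromide to give 2-ethenyl-5-methylhex-4-enoic acid F1. Oxalyl chloride with catalytic DMF should convert this into 2-ethenyl-5-methylhex-4-enoyl chloride F2. Slow addition of F2 to 13 and triethylamine in toluene should release the ketene by dehydrochlorination, and the route is rejoined at vinylketene 14. Capture by 13 gives 15, and heating at 80–110 °C carries it through 16 and 17 to phenol 18. Ketenes made from acid chlorides and tertiary amines are known to add to siloxyalkynes, and with vinylketenes the adducts go on to resorcinol monosilyl ethers.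

2. Step 3. Conjugate self-addition and anionic polymerisation of the unhindered vinyl ketone, or 1,4-addition of the amide base, may outpace clean enolate formation. The fallback sets out from ketone 5 and separates enolisation from the strong base. Soft enolisation with TMSOTf and Et3N (CH2Cl2, 0 °C) should give trimethyl[(7-methylocta-1,3,6-trien-3-yl)oxy]silane F3, a 2-siloxydiene that can be distilled free of enone and amine. Methyllithium (THF, 0 °C) should then liberate the amine-free enolate, so the route is rejoined at lithium dienolate 6, which is trifluoroacetylated to 7 and converted into 8 as in step 3.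

3. Step 5. Dibromomethyllithium or the amide bases may deprotonate the acidic α-position of the β,γ-unsaturated ester instead of adding to the carbonyl, with migration of the double bond into conjugation. The fallback sets out from ester 10 and reaches the ynolate by acetylide oxidation instead of carbenoid rearrangement. DIBAL-H (CH2Cl2, −78 °C) should give 4-methylpent-3-enal F4, which is used at once. Corey–Fuchs olefination (CBr4, PPh3, CH2Cl2, 0 °C) should give 1,1-dibromo-5-methylhexa-1,4-diene F5. n-BuLi (2 equiv, THF, −78 °C) should convert this into (5-methylhex-4-en-1-yn-1-yl)lithium F6 without isolation of the volatile alkyne. Oxidation of the acetylide with lithium tert-butyl peroxide (−78 → 0 °C), a known route to ynolates, rejoins the route at lithium ynolate 12, which is silylated to 13 as before.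

**Further compounds**

F1 | step 6 | 2-ethenyl-5-methylhex-4-enoic acid (racemic) | C=CC(CC=C(C)C)C(=O)O
F2 | step 6 | 2-ethenyl-5-methylhex-4-enoyl chloride (racemic) | C=CC(CC=C(C)C)C(=O)Cl
F3 | step 3 | trimethyl[(7-methylocta-1,3,6-trien-3-yl)oxy]silane | C=CC(O[Si](C)(C)C)=CCC=C(C)C
F4 | step 5 | 4-methylpent-3-enal | CC(C)=CCC=O
F5 | step 5 | 1,1-dibromo-5-methylhexa-1,4-diene | CC(C)=CCC=C(Br)Br
F6 | step 5 | (5-methylhex-4-en-1-yn-1-yl)lithium | CC(C)=CCC#C[Li]
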